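**Retrosynthetic overview**
1. The spiro-dihydropyran is made last: O–C11 and C13–C13′ come from an oxa-Diels–Alder reaction between the exocyclic C11=C13 of the eudesmanolide 19 and the cis-fused eudesmadienal 33.
2. Key disconnection: the γ-lactone of 19 (ring atoms C7, C8, O, C12, C11) is a CO2 unit spanning C11 and C8, and is cut to CO2 plus the 12-nor precursor 17. What makes this possible: C11 and C8 are 1,3-related across C7 of ring B; C11 is an sp2 carbon (it keeps C13 as =CH2) that can carry boron, and C8 is an sp3 ring carbon that can carry a sulfonate trans to the C7–C11 bond, so a carboxylate born on C11 closes on C8 with inversion to the cis-fused 8β,12-olide.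
3. 17 comes from 3-methylcyclohexenone: C10 is set by catalysis, ring A is closed onto ring B by aldol condensation, C4 is relayed by a suprafacial allylic-diazene hydrogen shift, and C7/C8 by anti opening of a vinyl epoxide.
4. 33 comes from (R)-carvone by conjugate addition and intramolecular enolate alkylation (methylenecyclohexane annulation), which relays C5′ and C10′ from C7′.
5. Order of ring formation: lactone half: ring B (bought), ring A (step 2), γ-lactone (step 11); enal half: ring B′ (carvone), ring A′ (step 16); dihydropyran (step 21).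

Key step: step 11

Remark: eudesmane numbering is used for both halves (primed for the enal half): C10 carries the angular methyl, C5 is the other ring-fusion carbon, C4 carries C15, C7 the side chain, C8 the lactone oxygen; β is the face of the C10 methyl group of that half.
Remark (assumption): in step 1 the antipode of the chiral ligand is taken that gives (S)-4; the other antipode would give the enantiomeric series.

Step 1
Reactants: 1 3-methylcyclohex-2-en-1-one; 2 2-(3-chloropropyl)-2-methyl-1,3-dioxolane
Product: 4 (S)-3-methyl-3-[3-(2-methyl-1,3-dioxolan-2-yl)propyl]cyclohexan-1-one, via Grignard reagent 3 (not isolated)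
Conditions: 2, Mg, THF/Et2O, 40 °C; then Cu(OTf)2 (3 mol%), chiral C2-symmetric imidazolinium salt (NHC precursor, 4 mol%), 1, Et2O, 0 °C
Reagents that add atoms: none
Why: Copper-catalysed asymmetric conjugate addition of a Grignard reagent to a β-substituted cyclohexenone, in which the chiral NHC–copper complex selects the enone face and sets the quaternary centre C10, the only stereocentre of this half set by catalysis.

Step 2
Reactants: 4 (S)-3-methyl-3-[3-(2-methyl-1,3-dioxolan-2-yl)propyl]cyclohexan-1-one
Product: 6 (4aR)-4a,8-dimethyl-3,4,4a,5,6,7-hexahydronaphthalen-1(2H)-one, via diketone 5 (not isolated)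
Conditions: 2 M HCl, THF, 25 °C; then KOH, MeOH, 65 °C
Reagents that add atoms: none
Why: Acid removes the dioxolane and base drives the intramolecular aldol condensation of the 1,7-diketone (C5 enolate onto the C4 ketone, six-membered ring A) to the conjugated tetrasubstituted enone, the only aldol product that can dehydrate; no new stereocentre.

Step 3
Reactants: 6 (4aR)-4a,8-dimethyl-3,4,4a,5,6,7-hexahydronaphthalen-1(2H)-one
Product: 7 (4aR)-4a,8-dimethyl-4a,5,6,7-tetrahydronaphthalen-1(4H)-one
Conditions: IBX (2 equiv), DMSO, 70 °C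
Reagents that add atoms: none
Why: IBX dehydrogenation of a ketone to an enone acts at the only enolisable CH2–CH2 unit (C7–C8) and should give the cross-conjugated dienone, which cannot aromatise because C10 is quaternary.

Step 4
Reactants: 7 (4aR)-4a,8-dimethyl-4a,5,6,7-tetrahydronaphthalen-1(4H)-one
Product: 8 7α,8α-epoxy-4,10-dimethyl-Δ4-octalin-6-one
Conditions: 30% H2O2, NaOH (0.3 equiv), MeOH, 0 °C
Reagents that add atoms: hydrogen peroxide, OO
Why: Weitz–Scheffer nucleophilic epoxidation takes the unhindered disubstituted C7=C8 and not the tetrasubstituted C4=C5, and the hydroperoxide adds to C8 anti to the axial C10 methyl group, so the oxirane should be α.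

Step 5
Reactants: 8 7α,8α-epoxy-4,10-dimethyl-Δ4-octalin-6-one
Product: 9 7α,8α-epoxy-4,10-dimethyl-Δ4-octalin-6β-ol
Conditions: L-Selectride, THF, −78 °C; aq. NH4Cl
Reagents that add atoms: none
Why: 1,2-Reduction by a bulky trialkylborohydride under steric approach control, in which the axial C10 methyl group (1,3 to C6) blocks the β-face so that hydride should enter from α and give the 6β-alcohol; conjugate reduction is shut off by the tetrasubstituted β-carbon.

Step 6
Reactants: 9 7α,8α-epoxy-4,10-dimethyl-Δ4-octalin-6β-ol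
Product: 12 7α,8α-epoxy-4β,10β-dimethyl-Δ5-octalin, via N-allyl sulfonylhydrazide 10 (not isolated), via allylic diazene 11 (not isolated)
Conditions: 2-nitrobenzenesulfonylhydrazide, PPh3, DEAD, N-methylmorpholine, −30 °C; then 23 °C
Reagents that add atoms: none
Why: Mitsunobu displacement by the sulfonylhydrazide inverts C6 (nitrogen α), loss of sulfinic acid gives the allylic diazene, and its retro-ene loss of N2 delivers hydrogen suprafacially to the α-face of C4 while the double bond moves to C5=C6 (reductive 1,3-transposition), so the C4 methyl group should end β, cis to the C10 methyl group.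

Step 7
Reactants: 12 7α,8α-epoxy-4β,10β-dimethyl-Δ5-octalin
Product: 13 7β-ethynyl-4β,10β-dimethyl-Δ5-octalin-8α-ol
Conditions: acetylene, n-BuLi, THF, −78 °C; BF3·OEt2, then 12, −78 °C
Reagents that add atoms: lithium acetylide, [Li+].[C-]#C
Why: Lewis acid-assisted SN2 opening of a vinyl epoxide by an alkynyllithium at the allylic carbon C7 with inversion (SN2′ attack at the fully substituted C5 is blocked), which should give the 7β-ethynyl group and keep the 8α-oxygen, the trans pair needed for step 11.

Step 8
Reactants: 13 7β-ethynyl-4β,10β-dimethyl-Δ5-octalin-8α-ol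
Product: 15 7β-(1-bromovinyl)-4β,10β-dimethyl-Δ5-octalin-8α-ol, via bromoalkenylborane 14 (not isolated)
Conditions: B-bromo-9-BBN (2.2 equiv), CH2Cl2, 0 °C; then AcOH, 23 °C
Reagents that add atoms: B-bromo-9-borabicyclo[3.3.1]nonane, BrB1C2CCCC1CCC2
Why: syn-Bromoboration of the terminal alkyne (bromine to the internal carbon C11, boron to C13) and protodeboronation should give the 2-bromo-1-alkene without touching a stereocentre.

Step 9
Reactants: 15 7β-(1-bromovinyl)-4β,10β-dimethyl-Δ5-octalin-8α-ol
Product: 16 7β-[1-(5,5-dimethyl-1,3,2-dioxaborinan-2-yl)vinyl]-4β,10β-dimethyl-Δ5-octalin-8α-ol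
Conditions: bis(neopentyl glycolato)diboron, PdCl2(PPh3)2 (3 mol%), PPh3, KOPh, toluene, 50 °C
Reagents that add atoms: bis(neopentyl glycolato)diboron, CC1(C)COB(OC1)B1OCC(C)(C)CO1
Why: Miyaura borylation of a 1-alkenyl bromide under the weak-base phenoxide conditions used for alkenyl halides, which a free secondary alcohol and the trisubstituted alkene tolerate.

Step 10
Reactants: 16 7β-[1-(5,5-dimethyl-1,3,2-dioxaborinan-2-yl)vinyl]-4β,10β-dimethyl-Δ5-octalin-8α-ol
Product: 17 7β-[1-(5,5-dimethyl-1,3,2-dioxaborinan-2-yl)vinyl]-4β,10β-dimethyl-Δ5-octalin-8α-yl methanesulfonate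
Conditions: MsCl, Et3N, CH2Cl2, −10 °C
Reagents that add atoms: methanesulfonyl chloride, CS(=O)(=O)Cl
Why: Sulfonylation of the equatorial secondary alcohol forms only an O–S bond, so C8 keeps its α-oxygen configuration.

Step 11
Reactants: 17 7β-[1-(5,5-dimethyl-1,3,2-dioxaborinan-2-yl)vinyl]-4β,10β-dimethyl-Δ5-octalin-8α-yl methanesulfonate
Product: 19 (3aR,5S,8aR,9aR)-5,8a-dimethyl-3-methylidene-3a,5,6,7,8,8a,9,9a-octahydronaphtho[2,3-b]furan-2(3H)-one, via cesium acrylate 18 (not isolated)
Conditions: CO2 (1 atm), CuI (5 mol%), bis(oxazoline) ligand (6 mol%), CsF (3 equiv), DMF, 90 °C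
Reagents that add atoms: carbon dioxide, O=C=O
Why: Fluoride turns the alkenylboronate into a borate that passes its C11 alkenyl group to copper(I), CO2 inserts into the Cu–C(sp2) bond (new C11–C12 bond), and the cesium 2-substituted acrylate 18 so formed is an internal nucleophile held three atoms from the C8 mesylate. The closest known reaction types are the copper-catalysed carboxylation of alkenylboronic esters with CO2 and the displacement of secondary sulfonates by cesium carboxylates in DMF with inversion. The γ-lactone closes 5-exo-tet by attack of a carboxylate oxygen on C8 from the β-face, anti to the α-mesylate (new O–C8 bond). C8 is the only new stereocentre and is set by this inversion, which puts O8 cis to the β C7–C11 bond fixed in step 7, so only the cis-fused 8β,12-olide can form; the 11(13)-methylene comes in unchanged from the alkenylboronate. The step needs carboxylation to outrun E2 loss or fluoride substitution of the mesylate, and O-alkylation to be the only fate of the carboxylate. The weakly basic CsF/DMF medium, the five-membered intramolecular closure and the absence of any other electrophilic or nucleophilic site should secure this.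

Step 12
Reactants: 20 5-chloropent-1-yne
Product: 22 2-bromo-5-chloropent-1-ene, via bromoalkenylborane 21 (not isolated)
Conditions: B-bromo-9-BBN, CH2Cl2, 0 °C; then AcOH, 23 °C
Reagents that add atoms: B-bromo-9-borabicyclo[3.3.1]nonane, BrB1C2CCCC1CCC2
Why: Bromoboration of the terminal alkyne and protodeboronation should give the 2-bromo-1-alkene that serves as bifunctional annulation reagent, the primary chloride being inert.

Step 13
Reactants: 23 (R)-carvone
Product: 24 (5R)-5-(3-chloroprop-1-en-2-yl)-2-methylcyclohex-2-en-1-one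
Conditions: Ca(OCl)2, solid CO2, CH2Cl2/H2O, 0 °C
Reagents that add atoms: calcium hypochlorite, [Ca+2].[O-]Cl.[O-]Cl
Why: Ene-type allylic chlorination by hypochlorous acid takes the electron-rich 1,1-disubstituted isopropenyl group and leaves the electron-poor enone alkene and the C7′ stereocentre untouched.

Step 14
Reactants: 24 (5R)-5-(3-chloroprop-1-en-2-yl)-2-methylcyclohex-2-en-1-one
Product: 25 (5R)-5-[3-(4-methoxyphenoxy)prop-1-en-2-yl]-2-methylcyclohex-2-en-1-one
Conditions: 4-methoxyphenol, K2CO3, KI (cat.), acetone, 56 °C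
Reagents that add atoms: 4-methoxyphenol, COc1ccc(O)cc1
Why: Williamson etherification of the allylic chloride by a phenoxide (SN2) installs an aryl ether that should survive the organometallic, basic and borane steps and is removed oxidatively in step 19.

Step 15
Reactants: 25 (5R)-5-[3-(4-methoxyphenoxy)prop-1-en-2-yl]-2-methylcyclohex-2-en-1-one; 22 2-bromo-5-chloropent-1-ene
Product: 27 (3R,5R)-3-(5-chloropent-1-en-2-yl)-5-[3-(4-methoxyphenoxy)prop-1-en-2-yl]-2-methylcyclohexan-1-one, via Grignard reagent 26 (not isolated)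
Conditions: 22, Mg, THF, 45 °C; then CuI (10 mol%), 25, THF, −40 °C; aq. NH4Cl
Reagents that add atoms: none
Why: Copper-catalysed conjugate addition of the alkenyl Grignard reagent to the 5-substituted cyclohexenone should occur trans to the C7′ side chain (axial attack anti to the pseudo-equatorial substituent), which sets C5′; the methyl-bearing carbon is obtained as a mixture that step 16 removes.

Step 16
Reactants: 27 (3R,5R)-3-(5-chloropent-1-en-2-yl)-5-[3-(4-methoxyphenoxy)prop-1-en-2-yl]-2-methylcyclohexan-1-one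
Product: 28 cis-fused 3-[3-(4-methoxyphenoxy)prop-1-en-2-yl]-8a-methyl-5-methylideneoctahydronaphthalen-1(2H)-one
Conditions: t-BuOK, t-BuOH/THF, 30 °C
Reagents that add atoms: none
Why: Intramolecular alkylation of the tetrasubstituted potassium enolate by the primary chloride (6-exo-tet, methylenecyclohexane annulation), in which the tether on C5′ reaches the enolate carbon only on its own face, so the ring fusion should be cis and the C10′ methyl group syn to H5′ and to the C7′ side chain.

Step 17
Reactants: 28 cis-fused 3-[3-(4-methoxyphenoxy)prop-1-en-2-yl]-8a-methyl-5-methylideneoctahydronaphthalen-1(2H)-one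
Product: 29 tosylhydrazone of 28
Conditions: TsNHNH2, EtOH, 78 °C
Reagents that add atoms: 4-methylbenzenesulfonohydrazide, Cc1ccc(cc1)S(=O)(=O)NN
Why: Condensation of the ketone with tosylhydrazide gives the tosylhydrazone without touching a stereocentre (C10′ is quaternary and C5′ is not α to the carbonyl).

Step 18
Reactants: 29 tosylhydrazone of 28
Product: 31 1-methoxy-4-({2-[(2S,4aS,8aS)-4a-methyl-8-methylidenedecahydronaphthalen-2-yl]prop-2-en-1-yl}oxy)benzene, via alkyl diazene 30 (not isolated)
Conditions: catecholborane, CHCl3, 0 °C; then NaOAc·3H2O, 60 °C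
Reagents that add atoms: none
Why: Reduction of the tosylhydrazone C=N by catecholborane followed by acetate-induced loss of sulfinate and N2 from the diazene is a mild ketone-to-methylene deoxygenation that should leave both 1,1-disubstituted alkenes and the allyl aryl ether intact.

Step 19
Reactants: 31 1-methoxy-4-({2-[(2S,4aS,8aS)-4a-methyl-8-methylidenedecahydronaphthalen-2-yl]prop-2-en-1-yl}oxy)benzene
Product: 32 2-[(2S,4aS,8aS)-4a-methyl-8-methylidenedecahydronaphthalen-2-yl]prop-2-en-1-ol
Conditions: ceric ammonium nitrate (2.5 equiv), MeCN/H2O, 0 °C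
Reagents that add atoms: none
Why: Oxidative cleavage of the 4-methoxyphenyl ether by cerium(IV) should release the primary allylic alcohol and benzoquinone.

Step 20
Reactants: 32 2-[(2S,4aS,8aS)-4a-methyl-8-methylidenedecahydronaphthalen-2-yl]prop-2-en-1-ol
Product: 33 2-[(2S,4aS,8aS)-4a-methyl-8-methylidenedecahydronaphthalen-2-yl]prop-2-enal
Conditions: activated MnO2, CH2Cl2, 23 °C
Reagents that add atoms: none
Why: Activated MnO2 oxidises the allylic alcohol selectively to the 2-substituted acrolein.

Step 21
Reactants: 19 (3aR,5S,8aR,9aR)-5,8a-dimethyl-3-methylidene-3a,5,6,7,8,8a,9,9a-octahydronaphtho[2,3-b]furan-2(3H)-one; 33 2-[(2S,4aS,8aS)-4a-methyl-8-methylidenedecahydronaphthalen-2-yl]prop-2-enal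
Product: 34 target spiro-dihydropyran lactone (CNP0108778.1)
Conditions: 33 (2 equiv), BHT (cat.), toluene, 130 °C, sealed tube
Reagents that add atoms: none
Why: Thermal oxa-Diels–Alder reaction of the 2-substituted acrolein (1-oxadiene) with the exocyclic C11=C13 of the α-methylene lactone, with the regiochemistry of acrolein dimerisation (oxygen to the carbonyl-bearing C11, CH2 to C13); the oxadiene should add to the convex α-face of the cis-fused lactone (the side of H7 and H8), which sets the spiro centre C11.

**Compound list**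
1 | 3-methylcyclohex-2-en-1-one | CC1=CC(=O)CCC1 | starting material
2 | 2-(3-chloropropyl)-2-methyl-1,3-dioxolane | CC1(CCCCl)OCCO1 | starting material
3 | [3-(2-methyl-1,3-dioxolan-2-yl)propyl]magnesium chloride | CC1(CCC[Mg]Cl)OCCO1 | intermediate
4 | (S)-3-methyl-3-[3-(2-methyl-1,3-dioxolan-2-yl)propyl]cyclohexan-1-one | O=C1C[C@](C)(CCCC2(C)OCCO2)CCC1 | intermediate
5 | (R)-3-methyl-3-(4-oxopentyl)cyclohexan-1-one | O=C1C[C@](C)(CCCC(C)=O)CCC1 | intermediate
6 | (4aR)-4a,8-dimethyl-3,4,4a,5,6,7-hexahydronaphthalen-1(2H)-one (C6 ketone, Δ4) | O=C1CCC[C@@]2(C)CCCC(C)=C12 | intermediate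
7 | (4aR)-4a,8-dimethyl-4a,5,6,7-tetrahydronaphthalen-1(4H)-one (Δ4,7-dien-6-one) | O=C1C=CC[C@@]2(C)CCCC(C)=C12 | intermediate
8 | 7α,8α-epoxy-4,10-dimethyl-Δ4-octalin-6-one (oxirane anti to the angular methyl) | O=C1[C@H]3O[C@H]3C[C@@]2(C)CCCC(C)=C12 | intermediate
9 | 7α,8α-epoxy-4,10-dimethyl-Δ4-octalin-6β-ol (hydroxyl syn to the angular methyl) | O[C@@H]1[C@H]3O[C@H]3C[C@@]2(C)CCCC(C)=C12 | intermediate
10 | N-(7α,8α-epoxy-4,10-dimethyl-Δ4-octalin-6α-yl)-2-nitrobenzenesulfonohydrazide | NN([C@H]1[C@H]3O[C@H]3C[C@@]2(C)CCCC(C)=C12)S(=O)(=O)c1ccccc1[N+](=O)[O-] | intermediate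
11 | (7α,8α-epoxy-4,10-dimethyl-Δ4-octalin-6α-yl)diazene | N=N[C@H]1[C@H]3O[C@H]3C[C@@]2(C)CCCC(C)=C12 | intermediate
12 | 7α,8α-epoxy-4β,10β-dimethyl-Δ5-octalin (vinyl epoxide) | C[C@H]1CCC[C@]2(C)C[C@@H]3O[C@@H]3C=C12 | intermediate
13 | 7β-ethynyl-4β,10β-dimethyl-Δ5-octalin-8α-ol | C[C@H]1CCC[C@]2(C)C[C@H](O)[C@@H](C#C)C=C12 | intermediate
14 | (Z)-2-bromoalkenyl-9-BBN adduct of 13 (drawn as the free alcohol) | C[C@H]1CCC[C@]2(C)C[C@H](O)[C@@H](/C(Br)=C/B3C4CCCC3CCC4)C=C12 | intermediate
15 | 7β-(1-bromovinyl)-4β,10β-dimethyl-Δ5-octalin-8α-ol | C[C@H]1CCC[C@]2(C)C[C@H](O)[C@@H](C(Br)=C)C=C12 | intermediate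
16 | 7β-[1-(5,5-dimethyl-1,3,2-dioxaborinan-2-yl)vinyl]-4β,10β-dimethyl-Δ5-octalin-8α-ol | C[C@H]1CCC[C@]2(C)C[C@H](O)[C@@H](C(=C)B3OCC(C)(C)CO3)C=C12 | intermediate
17 | 8α-methanesulfonate of 16 | C[C@H]1CCC[C@]2(C)C[C@H](OS(C)(=O)=O)[C@@H](C(=C)B3OCC(C)(C)CO3)C=C12 | intermediate
18 | cesium 2-(8α-mesyloxy-4β,10β-dimethyl-Δ5-octalin-7β-yl)acrylate | [Cs+].C[C@H]1CCC[C@]2(C)C[C@H](OS(C)(=O)=O)[C@@H](C(=C)C([O-])=O)C=C12 | intermediate
19 | (3aR,5S,8aR,9aR)-5,8a-dimethyl-3-methylidene-3a,5,6,7,8,8a,9,9a-octahydronaphtho[2,3-b]furan-2(3H)-one | C[C@H]1CCC[C@]2(C)C[C@H]3OC(=O)C(=C)[C@H]3C=C12 | intermediate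
20 | 5-chloropent-1-yne | C#CCCCCl | starting material
21 | (Z)-(2-bromo-5-chloropent-1-en-1-yl)-9-BBN | ClCCC/C(Br)=C/B1C2CCCC1CCC2 | intermediate
22 | 2-bromo-5-chloropent-1-ene | C=C(Br)CCCCl | intermediate
23 | (R)-carvone | O=C1C(C)=CC[C@H](C1)C(C)=C | starting material
24 | (5R)-5-(3-chloroprop-1-en-2-yl)-2-methylcyclohex-2-en-1-one | O=C1C(C)=CC[C@H](C1)C(CCl)=C | intermediate
25 | (5R)-5-[3-(4-methoxyphenoxy)prop-1-en-2-yl]-2-methylcyclohex-2-en-1-one | O=C1C(C)=CC[C@H](C1)C(COc2ccc(OC)cc2)=C | intermediate
26 | (5-chloropent-1-en-2-yl)magnesium bromide | C=C([Mg]Br)CCCCl | intermediate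
27 | (3R,5R)-3-(5-chloropent-1-en-2-yl)-5-[3-(4-methoxyphenoxy)prop-1-en-2-yl]-2-methylcyclohexan-1-one (3,5-trans; C2 epimers) | O=C1C(C)[C@H](C(=C)CCCCl)C[C@H](C1)C(COc2ccc(OC)cc2)=C | intermediate
28 | cis-fused 3-[3-(4-methoxyphenoxy)prop-1-en-2-yl]-8a-methyl-5-methylideneoctahydronaphthalen-1(2H)-one (8a-methyl, 4a-H and 3-side chain all syn) | C=C1CCC[C@@]2(C)C(=O)C[C@H](C(COc3ccc(OC)cc3)=C)C[C@@H]12 | intermediate
29 | tosylhydrazone of 28 | C=C1CCC[C@@]2(C)C(=NNS(=O)(=O)c3ccc(C)cc3)C[C@H](C(COc3ccc(OC)cc3)=C)C[C@@H]12 | intermediate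
30 | alkyl diazene from 29 | C=C1CCC[C@@]2(C)C(N=N)C[C@H](C(COc3ccc(OC)cc3)=C)C[C@@H]12 | intermediate
31 | 1-methoxy-4-({2-[(2S,4aS,8aS)-4a-methyl-8-methylidenedecahydronaphthalen-2-yl]prop-2-en-1-yl}oxy)benzene | C=C1CCC[C@@]2(C)CC[C@H](C(COc3ccc(OC)cc3)=C)C[C@@H]12 | intermediate
32 | 2-[(2S,4aS,8aS)-4a-methyl-8-methylidenedecahydronaphthalen-2-yl]prop-2-en-1-ol | C=C1CCC[C@@]2(C)CC[C@H](C(CO)=C)C[C@@H]12 | intermediate
33 | 2-[(2S,4aS,8aS)-4a-methyl-8-methylidenedecahydronaphthalen-2-yl]prop-2-enal (cis-fused; methyl, H5′ and side chain all syn) | C=C1CCC[C@@]2(C)CC[C@H](C(C=O)=C)C[C@@H]12 | intermediate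
34 | CNP0108778.1 | C=C1CCC[C@@]2(C)CC[C@H](C3=CO[C@@]4(CC3)C(=O)O[C@@H]3C[C@@]5(C)CCC[C@H](C)C5=C[C@@H]34)C[C@@H]12 | target

**Totals**
Total step count: 21.
Longest linear sequence: 12 steps (steps 1–11, then step 21).

**Steps most likely to fail**

Step 11 (key step). The mesylate may be lost by fluoride-induced E2 elimination or substitution before boron-to-copper transfer and CO2 insertion are complete, and the backside attack on C8 is slowed because it runs syn to the axial C10 methyl group. The fallback sets out from 16, which has no leaving group. Carboxylation of 16 under the same Cu/CsF/CO2 conditions and acidification should give 2-(8α-hydroxy-4β,10β-dimethyl-Δ5-octalin-7β-yl)acrylic acid F1. A Mitsunobu lactonisation (PPh3, DIAD, THF, 0 °C) then activates the C8 hydroxyl, and the carboxylate oxygen displaces it with inversion. This closes the same O–C8 bond and returns to the route at 19.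

Step 6. The Mitsunobu displacement at the hindered axial allylic alcohol may be diverted by ionisation, by participation of the neighbouring oxirane or by elimination, and the sulfinic acid released may open the vinyl epoxide. The fallback sets out from 9 and uses the thermally stable reagent N-isopropylidene-N′-(2-nitrobenzenesulfonyl)hydrazine in the Mitsunobu step (PPh3, DEAD, THF, 0 to 23 °C) to give the isolable N-allyl-N′-isopropylidene sulfonylhydrazide F2. Hydrolysis of F2 in trifluoroethanol/water at 23 °C then generates the sulfonylhydrazide under near-neutral conditions; it should lose sulfinate and N2 by the same suprafacial shift and return to the route at 12.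

Step 5. Hydride delivery anti to the oxirane (β-face) may compete with delivery anti to the axial methyl group, and the alkoxide may undergo epoxide migration. The fallback sets out from 7 and reduces before the oxirane exists.
- L-Selectride should give 4,10-dimethyl-Δ4,7-octalin-6β-ol F3 by α-attack alone.
- Silylation (TBSCl, imidazole) gives the silyl ether F4.
- OsO4/NMO takes the disubstituted C7=C8 anti to both the silyloxy group and the angular methyl group, leaving the tetrasubstituted alkene, to give the 7α,8α-diol F5.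
- A one-pot orthoester, acetyl bromide and K2CO3/MeOH sequence converts the cis-diol into the oxirane with retention, giving the 7α,8α-epoxy silyl ether F6.
- TBAF returns to the route at 9.

**Further compounds**
F1 | step 11 | 2-(8α-hydroxy-4β,10β-dimethyl-Δ5-octalin-7β-yl)acrylic acid | C[C@H]1CCC[C@]2(C)C[C@H](O)[C@@H](C(=C)C(O)=O)C=C12
F2 | step 6 | N-(7α,8α-epoxy-4,10-dimethyl-Δ4-octalin-6α-yl)-N′-isopropylidene-2-nitrobenzenesulfonohydrazide | CC(C)=NN([C@H]1[C@H]3O[C@H]3C[C@@]2(C)CCCC(C)=C12)S(=O)(=O)c1ccccc1[N+](=O)[O-]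
F3 | step 5 | 4,10-dimethyl-Δ4,7-octalin-6β-ol | O[C@@H]1C=CC[C@@]2(C)CCCC(C)=C12
F4 | step 5 | 6β-(tert-butyldimethylsilyloxy)-4,10-dimethyl-Δ4,7-octalin | CC(C)(C)[Si](C)(C)O[C@@H]1C=CC[C@@]2(C)CCCC(C)=C12
F5 | step 5 | 6β-(tert-butyldimethylsilyloxy)-4,10-dimethyl-Δ4-octalin-7α,8α-diol | CC(C)(C)[Si](C)(C)O[C@@H]1[C@@H](O)[C@@H](O)C[C@@]2(C)CCCC(C)=C12
F6 | step 5 | 6β-(tert-butyldimethylsilyloxy)-7α,8α-epoxy-4,10-dimethyl-Δ4-octalin | CC(C)(C)[Si](C)(C)O[C@@H]1[C@H]3O[C@H]3C[C@@]2(C)CCCC(C)=C12
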